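**Retrosynthetic overview**

1. Late stage: the phenols at O5, O7 and guaiacyl O4 are unmasked last by one hydrogenolysis. The C9 acetate comes from selective acetylation of a 7,9-diol, and C9 itself from reduction of an ethyl ester.
2. Feature and key disconnection: side-chain C8 is bonded at once to O4' of the tricin B ring, to the carbinol carbon C7 (which carries the guaiacyl ring) and to C9. C8 is therefore treated as a carbene carbon, and C8–O4' and C7–C8, with both stereocentres, are cut in one three-component disconnection to ethyl diazoacetate, 5,7-di-O-benzyltricin and O-benzylvanillin.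
3. Phenol component: the pyranone C ring (O1–C2 bond) is made by oxidative cyclisation of a 2'-hydroxychalcone from di-O-benzylphloroacetophenone and 4-O-MOM-syringaldehyde. The MOM group is then removed so that O4'–H is the only O–H offered to the carbene.
4. Ring order: rings A and B and the guaiacyl ring are bought. Ring C is the only ring formed (step 4), before the key step, which closes no ring.

Key step: step 6

Assumption: primed locants are the tricin B ring and C7/C8/C9 are the carbinol, aryloxy-bearing and terminal side-chain carbons. The sense of induction of the chiral phosphoric acid cannot be derived a priori, so the TRIP enantiomer is chosen to deliver the (2R,3R) product once the first experiment shows that sense.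

**Step 1**
Reactants: 1 2',4',6'-trihydroxyacetophenone
Product: 2 1-[2,4-bis(benzyloxy)-6-hydroxyphenyl]ethan-1-one
Conditions: BnBr (2.1 equiv), K2CO3 (2.2 equiv), DMF, rt to 60 °C
Reagents that add atoms: benzyl bromide, BrCc1ccccc1
Why: Williamson etherification in which the two free phenols react while the 2'-hydroxyl, locked in a hydrogen bond to the acetyl carbonyl, is expected to stay untouched with two equivalents of halide.

**Step 2**
Reactants: 3 syringaldehyde
Product: 4 3,5-dimethoxy-4-(methoxymethoxy)benzaldehyde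
Conditions: MOMCl (1.5 equiv), i-Pr2NEt, CH2Cl2, 0 °C to rt
Reagents that add atoms: chloromethyl methyl ether, COCCl
Why: O-alkylation of the phenol with the small, reactive chloromethyl ether should proceed despite the two flanking methoxy groups and gives an acetal that survives base and oxidation but is cleaved by dilute acid without loss of benzyl ethers.

**Step 3**
Reactants: 2 1-[2,4-bis(benzyloxy)-6-hydroxyphenyl]ethan-1-one; 4 3,5-dimethoxy-4-(methoxymethoxy)benzaldehyde
Product: 5 (E)-1-[2,4-bis(benzyloxy)-6-hydroxyphenyl]-3-[3,5-dimethoxy-4-(methoxymethoxy)phenyl]prop-2-en-1-one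
Conditions: 50% aq KOH, EtOH/THF, rt, 48 h
Reagents that add atoms: none
Why: Claisen–Schmidt condensation of the acetyl enolate with a non-enolisable aldehyde should give the E-chalcone, all protecting groups being stable to base.

**Step 4**
Reactants: 5 (E)-1-[2,4-bis(benzyloxy)-6-hydroxyphenyl]-3-[3,5-dimethoxy-4-(methoxymethoxy)phenyl]prop-2-en-1-one
Product: 7 5,7-bis(benzyloxy)-2-[3,5-dimethoxy-4-(methoxymethoxy)phenyl]-4H-chromen-4-one, via flavanone 6 (not isolated)
Conditions: I2 (10 mol %), DMSO, 130 °C
Reagents that add atoms: none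
Why: Iodine-catalysed oxidative cyclisation of a 2'-hydroxychalcone, in which 6-endo oxa-Michael closure of ring C to the flavanone is followed by α-iodination and loss of HI with DMSO as terminal oxidant, is a standard entry to benzyl-protected polyoxygenated flavones.

**Step 5**
Reactants: 7 5,7-bis(benzyloxy)-2-[3,5-dimethoxy-4-(methoxymethoxy)phenyl]-4H-chromen-4-one
Product: 8 5,7-bis(benzyloxy)-2-(4-hydroxy-3,5-dimethoxyphenyl)-4H-chromen-4-one (5,7-di-O-benzyltricin)
Conditions: 3 M HCl, MeOH/THF, 45 °C
Reagents that add atoms: none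
Why: Acid-catalysed methanolysis of the MOM acetal should free only the 4'-phenol, because aryl benzyl ethers, the 5-O-benzyl group included, withstand dilute HCl at this temperature (any MOM already lost in step 4 converges on the same product).

**Step 6**
Reactants: 8 5,7-di-O-benzyltricin; 9 4-benzyloxy-3-methoxybenzaldehyde; 10 ethyl diazoacetate
Product: 13 erythro ethyl (2R,3R)-2-(5,7-di-O-benzyltricin-4'-yloxy)-3-(4-benzyloxy-3-methoxyphenyl)-3-hydroxypropanoate, via rhodium-bound ethoxycarbonylcarbene 11 (not isolated), via protic oxonium ylide 12 (not isolated)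
Conditions: Rh2(OAc)4 (2 mol %), TRIP [3,3'-bis(2,4,6-triisopropylphenyl)-BINOL hydrogen phosphate] (10 mol %, the enantiomer that gives 13), 4 Å MS, CH2Cl2, −20 °C; 10 (1.5 equiv) by syringe pump over 4 h into 8 (1.0 equiv) and 9 (2.0 equiv)
Reagents that add atoms: none
Why: Proposed new method: Rh2(OAc)4 decomposes 10 to the electrophilic carbene 11, the only O–H group of 8 (the 4'-phenol, O5 and O7 being benzylated) adds to it to give the protic oxonium ylide 12 (a rhodium-associated enol), and this is intercepted at carbon by aldehyde 9 held in the hydrogen-bond network of the chiral phosphoric acid before the 1,2-proton shift that would end in plain O–H insertion, so that C8–O4' and C7–C8 form in one operation and the hindered 2,6-dimethoxyphenol only has to attack a carbene, never a secondary sp3 carbon. The closest known reaction type is the Rh(II)/chiral Brønsted acid co-catalysed three-component coupling of aryldiazoacetates with alcohols or water and imines or activated aldehydes through trapped oxonium ylides; a phenol, an acceptor-only diazoacetate and an electron-rich benzaldehyde together are not established. No ring is closed. Both stereocentres arise in the C–C bond-forming addition: the bifunctional phosphoric acid is expected to bridge the enol O–H and the aldehyde carbonyl in a cyclic transition state, which is to fix the anti (erythro) relationship of C7–OH and C8–OAr and, through its 3,3'-aryl pocket, the aldehyde face and thus the (2R,3R) configuration. The step needs chemoselectivity for the phenol (secured by benzylation of every other hydroxyl and by sieves that exclude water) and trapping faster than proton transfer (favoured by low temperature, excess aldehyde and slow addition of 10, which also suppresses carbene dimerisation).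

**Step 7**
Reactants: 13 erythro ethyl (2R,3R)-2-(5,7-di-O-benzyltricin-4'-yloxy)-3-(4-benzyloxy-3-methoxyphenyl)-3-hydroxypropanoate
Product: 14 5,7-bis(benzyloxy)-2-(4-{[(1R,2S)-1-(4-benzyloxy-3-methoxyphenyl)-1,3-dihydroxypropan-2-yl]oxy}-3,5-dimethoxyphenyl)-4H-chromen-4-one
Conditions: NaBH4 (4 equiv), THF/EtOH 2:1, 0 °C to rt
Reagents that add atoms: none
Why: Borohydride reduction of an α-aryloxy-β-hydroxy ester, activated inductively and by hydride delivery from the C7 alkoxyborohydride, should go at or below room temperature where the donor-substituted pyranone carbonyl (a vinylogous ester) is inert, and no stereocentre is touched (the C8 descriptor changes from R to S only through the priority change).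

**Step 8**
Reactants: 14 5,7-bis(benzyloxy)-2-(4-{[(1R,2S)-1-(4-benzyloxy-3-methoxyphenyl)-1,3-dihydroxypropan-2-yl]oxy}-3,5-dimethoxyphenyl)-4H-chromen-4-one
Product: 15 (2S,3R)-3-(4-benzyloxy-3-methoxyphenyl)-2-(5,7-di-O-benzyltricin-4'-yloxy)-3-hydroxypropyl acetate
Conditions: AcCl (1.2 equiv), 2,4,6-collidine (2 equiv), CH2Cl2, −78 °C
Reagents that add atoms: acetyl chloride, CC(Cl)=O
Why: Kinetically controlled acylation with acetyl chloride and a hindered pyridine base at −78 °C acetylates primary alcohols in the presence of secondary ones, and here the secondary hydroxyl is in addition benzylic and flanked by the bulky aryloxy group.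

**Step 9**
Reactants: 15 (2S,3R)-3-(4-benzyloxy-3-methoxyphenyl)-2-(5,7-di-O-benzyltricin-4'-yloxy)-3-hydroxypropyl acetate
Product: 16 (2S,3R)-2-[4-(5,7-dihydroxy-4-oxo-4H-chromen-2-yl)-2,6-dimethoxyphenoxy]-3-hydroxy-3-(4-hydroxy-3-methoxyphenyl)propyl acetate (CNP0157817.1)
Conditions: H2 (1 atm), 10% Pd/C, EtOAc/THF, rt
Reagents that add atoms: none
Why: Catalytic hydrogenolysis of the three aryl benzyl ethers under neutral conditions is expected, as is usual for arylglycerol β-aryl ethers and for flavones, to leave the benzylic alcohol, the primary acetate and the pyranone C2=C3 bond intact and does not affect C7 or C8.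

**Compound list**

1 | 2',4',6'-trihydroxyacetophenone | CC(=O)c1c(O)cc(O)cc1O | starting material
2 | 1-[2,4-bis(benzyloxy)-6-hydroxyphenyl]ethan-1-one | CC(=O)c1c(O)cc(OCc2ccccc2)cc1OCc1ccccc1 | intermediate
3 | syringaldehyde | COc1cc(C=O)cc(OC)c1O | starting material
4 | 3,5-dimethoxy-4-(methoxymethoxy)benzaldehyde | COCOc1c(OC)cc(C=O)cc1OC | intermediate
5 | (E)-1-[2,4-bis(benzyloxy)-6-hydroxyphenyl]-3-[3,5-dimethoxy-4-(methoxymethoxy)phenyl]prop-2-en-1-one | COCOc1c(OC)cc(/C=C/C(=O)c2c(O)cc(OCc3ccccc3)cc2OCc2ccccc2)cc1OC | intermediate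
6 | 5,7-bis(benzyloxy)-2-[3,5-dimethoxy-4-(methoxymethoxy)phenyl]chroman-4-one (racemic flavanone) | COCOc1c(OC)cc(C2CC(=O)c3c(OCc4ccccc4)cc(OCc4ccccc4)cc3O2)cc1OC | intermediate (not isolated)
7 | 5,7-bis(benzyloxy)-2-[3,5-dimethoxy-4-(methoxymethoxy)phenyl]-4H-chromen-4-one | COCOc1c(OC)cc(-c2cc(=O)c3c(OCc4ccccc4)cc(OCc4ccccc4)cc3o2)cc1OC | intermediate
8 | 5,7-di-O-benzyltricin | COc1cc(-c2cc(=O)c3c(OCc4ccccc4)cc(OCc4ccccc4)cc3o2)cc(OC)c1O | intermediate
9 | 4-benzyloxy-3-methoxybenzaldehyde | COc1cc(C=O)ccc1OCc1ccccc1 | starting material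
10 | ethyl diazoacetate | CCOC(=O)C=[N+]=[N-] | starting material
11 | ethoxycarbonylcarbene, rhodium-bound (drawn without the dirhodium unit) | CCOC(=O)[CH] | intermediate (not isolated)
12 | protic oxonium ylide from 11 and 8 (drawn metal-free) | CCOC(=O)[CH-][OH+]c1c(OC)cc(-c2cc(=O)c3c(OCc4ccccc4)cc(OCc4ccccc4)cc3o2)cc1OC | intermediate (not isolated)
13 | erythro ethyl (2R,3R)-2-(5,7-di-O-benzyltricin-4'-yloxy)-3-(4-benzyloxy-3-methoxyphenyl)-3-hydroxypropanoate | COc1cc([C@@H](O)[C@H](C(=O)OCC)Oc2c(OC)cc(-c3cc(=O)c4c(OCc5ccccc5)cc(OCc5ccccc5)cc4o3)cc2OC)ccc1OCc1ccccc1 | intermediate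
14 | (1R,2S)-1-(4-benzyloxy-3-methoxyphenyl)-2-(5,7-di-O-benzyltricin-4'-yloxy)propane-1,3-diol | COc1cc([C@@H](O)[C@H](CO)Oc2c(OC)cc(-c3cc(=O)c4c(OCc5ccccc5)cc(OCc5ccccc5)cc4o3)cc2OC)ccc1OCc1ccccc1 | intermediate
15 | (2S,3R)-3-(4-benzyloxy-3-methoxyphenyl)-2-(5,7-di-O-benzyltricin-4'-yloxy)-3-hydroxypropyl acetate | COc1cc([C@@H](O)[C@H](COC(C)=O)Oc2c(OC)cc(-c3cc(=O)c4c(OCc5ccccc5)cc(OCc5ccccc5)cc4o3)cc2OC)ccc1OCc1ccccc1 | intermediate
16 | (2S,3R)-2-[4-(5,7-dihydroxy-4-oxo-4H-chromen-2-yl)-2,6-dimethoxyphenoxy]-3-hydroxy-3-(4-hydroxy-3-methoxyphenyl)propyl acetate | COc1cc([C@@H](O)[C@H](COC(C)=O)Oc2c(OC)cc(-c3cc(=O)c4c(O)cc(O)cc4o3)cc2OC)ccc1O | target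

**Totals**

Total step count: 9. Longest linear sequence: 8 steps (1, 3, 4, 5, 6, 7, 8, 9 from compound 1; equally 2–9 from compound 3).

**Steps most likely to fail**

Step 6 (proposed new method). The 1,2-proton shift of ylide 12, which the phosphoric acid can itself shuttle, may outrun addition to the weakly electrophilic aldehyde so that only O–H insertion is seen, or the addition may proceed with poor anti or facial selectivity. The fallback uses a chiral-auxiliary aldol; it sets out from 8 and 9 and returns at 15. Phenol 8 is O-alkylated at a primary carbon with commercial (R)-4-benzyl-3-(chloroacetyl)oxazolidin-2-one (K2CO3, cat. KI, acetone) to give (R)-4-benzyl-3-[(5,7-di-O-benzyltricin-4'-yloxy)acetyl]oxazolidin-2-one F1. An Evans boron aldol of F1 with 9 (Bu2BOTf, i-Pr2NEt, CH2Cl2, −78 to 0 °C) should give the syn (threo) imide adduct F2, in which C8 already has the target configuration and C7 the opposite one. Reductive removal of the auxiliary (NaBH4, THF/H2O) gives the threo (1S,2S)-diol F3, and acetylation as in step 8 gives the threo primary acetate F4. Mitsunobu inversion at C7 with chloroacetic acid (PPh3, DIAD, toluene) gives the erythro 7-O-chloroacetyl 9-O-acetyl diester F5, from which thiourea/NaHCO3 in EtOH/THF removes the chloroacetyl group selectively to deliver 15. Any SN1 leakage in the inversion gives only the separable threo diastereomer, since C8 fixes the absolute configuration.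

Step 7. Retro-aldol fragmentation or epimerisation at C8 through the C7 alkoxide may occur under basic borohydride, and the pyranone carbonyl may begin to be reduced if the ester needs forcing. The fallback masks the carbinol first; it sets out from 13 and returns at 15, and it also removes the need for selectivity in step 8. Silylation of 13 (TBSOTf, 2,6-lutidine, CH2Cl2, −78 °C) gives the C7 tert-butyldimethylsilyl ether of the ester F6. Reduction with LiBH4 (THF, 0 °C) gives the C7-silylated primary alcohol F7, acetylation (Ac2O, pyridine, DMAP) gives the C7-silylated acetate F8, and HF·pyridine in THF at 0 °C frees the benzylic hydroxyl to give 15.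

Step 4. Hydrogen iodide formed at 130 °C may strip the 5-O-benzyl group, or iodine may substitute the electron-rich A ring. The fallback separates ring closure from dehydrogenation under non-acidic conditions; it sets out from 5 and returns at 7. Chalcone 5 is cyclised by oxa-Michael addition (NaOAc, EtOH, reflux) to the flavanone 6, which is isolated and dehydrogenated with DDQ in dioxane at reflux to give 7.

**Further compounds**

F1 | step 6 | (R)-4-benzyl-3-[(5,7-di-O-benzyltricin-4'-yloxy)acetyl]oxazolidin-2-one | COc1cc(-c2cc(=O)c3c(OCc4ccccc4)cc(OCc4ccccc4)cc3o2)cc(OC)c1OCC(=O)N1[C@H](Cc2ccccc2)COC1=O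
F2 | step 6 | syn (threo) Evans aldol adduct of F1 and 9, C7-epimeric to the target series, (R)-4-benzyloxazolidinone imide | COc1cc([C@H](O)[C@H](C(=O)N2[C@H](Cc3ccccc3)COC2=O)Oc2c(OC)cc(-c3cc(=O)c4c(OCc5ccccc5)cc(OCc5ccccc5)cc4o3)cc2OC)ccc1OCc1ccccc1
F3 | step 6 | threo (1S,2S)-1-(4-benzyloxy-3-methoxyphenyl)-2-(5,7-di-O-benzyltricin-4'-yloxy)propane-1,3-diol | COc1cc([C@H](O)[C@H](CO)Oc2c(OC)cc(-c3cc(=O)c4c(OCc5ccccc5)cc(OCc5ccccc5)cc4o3)cc2OC)ccc1OCc1ccccc1
F4 | step 6 | threo (2S,3S)-3-(4-benzyloxy-3-methoxyphenyl)-2-(5,7-di-O-benzyltricin-4'-yloxy)-3-hydroxypropyl acetate | COc1cc([C@H](O)[C@H](COC(C)=O)Oc2c(OC)cc(-c3cc(=O)c4c(OCc5ccccc5)cc(OCc5ccccc5)cc4o3)cc2OC)ccc1OCc1ccccc1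
F5 | step 6 | erythro (2S,3R)-3-(4-benzyloxy-3-methoxyphenyl)-3-(chloroacetoxy)-2-(5,7-di-O-benzyltricin-4'-yloxy)propyl acetate | COc1cc([C@@H](OC(=O)CCl)[C@H](COC(C)=O)Oc2c(OC)cc(-c3cc(=O)c4c(OCc5ccccc5)cc(OCc5ccccc5)cc4o3)cc2OC)ccc1OCc1ccccc1
F6 | step 7 | ethyl (2R,3R)-3-(4-benzyloxy-3-methoxyphenyl)-3-(tert-butyldimethylsilyloxy)-2-(5,7-di-O-benzyltricin-4'-yloxy)propanoate | COc1cc([C@@H](O[Si](C)(C)C(C)(C)C)[C@H](C(=O)OCC)Oc2c(OC)cc(-c3cc(=O)c4c(OCc5ccccc5)cc(OCc5ccccc5)cc4o3)cc2OC)ccc1OCc1ccccc1
F7 | step 7 | (2S,3R)-3-(4-benzyloxy-3-methoxyphenyl)-3-(tert-butyldimethylsilyloxy)-2-(5,7-di-O-benzyltricin-4'-yloxy)propan-1-ol | COc1cc([C@@H](O[Si](C)(C)C(C)(C)C)[C@H](CO)Oc2c(OC)cc(-c3cc(=O)c4c(OCc5ccccc5)cc(OCc5ccccc5)cc4o3)cc2OC)ccc1OCc1ccccc1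
F8 | step 7 | (2S,3R)-3-(4-benzyloxy-3-methoxyphenyl)-3-(tert-butyldimethylsilyloxy)-2-(5,7-di-O-benzyltricin-4'-yloxy)propyl acetate | COc1cc([C@@H](O[Si](C)(C)C(C)(C)C)[C@H](COC(C)=O)Oc2c(OC)cc(-c3cc(=O)c4c(OCc5ccccc5)cc(OCc5ccccc5)cc4o3)cc2OC)ccc1OCc1ccccc1
F0 | step 4 | none | none
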